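You cannot read how fast the target dies from a curve on which it is still being made, because the fall you see is decay minus making. Here is what is known and asked:

common to all: precatalyst 5 mol%

| charge | starting material | partner | second substrate | temperature | remark | time |
|---|---|---|---|---|---|---|
| winter | 0.050 M | 2 equiv | 1 equiv | 85 °C | run made earlier |  |
| noon | 0.050 M | 2 equiv | 0.50 equiv | 100 °C | run made earlier |  |
| dawn | 0.050 M | 2 equiv | 0.75 equiv | 85 °C | run made earlier |  |
| summer | 0.10 M | 2 equiv | 1 equiv | 100 °C | run made earlier |  |
| north-west | 0.050 M | 2.00 equiv (fed, over 4.0 h) | 1.00 equiv |  | the addition at 60 °C, then warmed to 100 °C; the feed brings no volume worth counting | 5.0 h |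
| north | 0.050 M | 2.00 equiv | 1.00 equiv (fed, over 4.0 h) | 100 °C | all else is in the flask from the start; the feed brings no volume worth counting | 5.0 h |
| south | 0.050 M | 2.00 equiv | 1.00 equiv | 100 °C | everything together at the start | 5.0 h |
| north-east | 0.050 M | 2.00 equiv (fed, over 25 min) | 1.00 equiv | 100 °C | all else is in the flask from the start; the feed brings no volume worth counting | 5.0 h |
| south-west | 0.050 M | 2.00 equiv (fed, over 4.0 h) | 1.00 equiv | 100 °C | all else is in the flask from the start; the feed brings no volume worth counting | 5.0 h |

- winter (time / h: target / %): 0.833: 14.7; 2.00: 25.5; 3.00: 22.3; 4.00: 16.5; 5.00: 10.6; 6.00: 6.8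
- noon (time / h: target / %): 0.500: 15.1; 0.667: 15.6; 1.00: 13.0; 1.50: 8.3; 2.50: 2.9; 4.00: 1.0; 6.00: 0.4
- dawn (time / h: target / %): 1.00: 18.7; 1.33: 23.7; 2.00: 27.2; 3.00: 23.3; 5.00: 12.0; 8.00: 4.1; 12.0: 1.3
- summer (time / h: target / %): 0.500: 26.8; 0.833: 13.1; 1.50: 3.1; 3.00: 1.9; 6.00: 0.4

(scatter of a reading: 0.5 percentage points)



* which flask leads in amount of target, in percent of the starting material charged ("all alike" within 1.5 percentage points) (north-west / north / south / north-east / south-west / all alike)
* how much target is there at the end, in percent of the starting material charged: north-west
* how much target is there at the end, in percent of the starting material charged: north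
* how much target is there at the end, in percent of the starting material charged: south
* how much target is there at the end, in percent of the starting material charged: north-east
* how much target is there at the end, in percent of the starting material charged: south-west

Write P for the target and r for its rate of making, and suppose that the target decays by a first-order step. Then

dP/dt = r − P/τ

where τ is the mean time a target molecule survives. If r holds steady, P climbs towards a level where making and decay balance, the steady state of your kinetics course:

P(t) = rτ(1 − e^(−t/τ))

The best look at τ is a steep fall. Summer goes from 26.8% at 0.500 h to 3.1% at 1.50 h, a factor of 8.65, and noon goes from 8.3% at 1.50 h to 2.9% at 2.50 h, a factor of 2.86, so summer's stretch is the one to use. Taking that fall as pure decay gives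

τ = 0.464 h

This is the target's lifetime at 100 °C, as a reading. Any making during the fall slows it, so the real lifetime can only be shorter.

Now take north-west, which spends its last 1.00 h at 100 °C. That stretch is longer than τ, so I set aside whatever target the cold stage leaves. I assume that the warmed flask makes target as noon did in its first 0.500 h:

r = 0.302 h⁻¹ (fraction of the charge per hour)

rτ = 14.0%

P = 12.4%

South has no such late start. Noon and summer, its nearest runs, are down to 0.4% and 0.4% at 6.00 h, so I put north-west ahead of south.

The forecast also names north-west as the leader, with 13% in a range of 6% to 20%, slightly above my figure, gives 6% for north, 0.5% for south, 0.7% for north-east and 6% for south-west, and says of north-west “so it should lead”.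

North-west gives 10.0% and leads, with south-west at 2.24%, north-east at 0.477%, south at 0.423% and north at 0.145%. With the path from target to over-reaction product struck out, north-west ends at 55.3% instead.

    second substrate + partner + free catalyst → free catalyst + second product (k = 1.40 L² mol⁻² s⁻¹, Ea = 44.0 kJ mol⁻¹)
    second substrate + free catalyst → spent catalyst (k = 0.00680 L mol⁻¹ s⁻¹, Ea = 76.0 kJ mol⁻¹)
    starting material + partner + free catalyst → free catalyst + target (k = 3.70 L² mol⁻² s⁻¹, Ea = 43.0 kJ mol⁻¹)
    partner + precatalyst → free catalyst + spent reagent (k = 0.00360 L mol⁻¹ s⁻¹, Ea = 78.0 kJ mol⁻¹)
    target → over-reaction product (k = 0.00110 s⁻¹, Ea = 121 kJ mol⁻¹)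
    (constants at 100 °C)

Now read the balance backwards for south-west, taking r = P/τ. Its 2.24% at 5.00 h, divided by the τ read from summer, gives 0.0484 h⁻¹, but that τ is longer than the 0.253 h given by the last constant above, so the making rate comes out higher, at 0.0888 h⁻¹, still below the 0.302 h⁻¹ of noon's opening.

The earlier runs and the new flask come from a simulation from invented constants, noise included.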